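The data are calculated for an exercise, and the scatter is random.

Take a small charge of X. If each J takes one X, as we assume, then in winter, with X at 0.250 M against J at 0.50 M, X is the limiting reagent and J keeps half of its charge. Friday's run, charged much the same, reads E at 24% at 3.00 min and lower afterwards, which is less than that half, so we name J for winter.

in all of them: J 0.50 M
- Friday's: X 0.21 M; run made earlier
- Sunday's: X 0.58 M; run made earlier
- Thursday's: X 1.3 M; run made earlier
- winter: X 0.250 M; time 80 min
- dusk: X 1.25 M; time 80 min

| Friday's: time / min | Friday's: E / % | Sunday's: time / min | Sunday's: E / % | Thursday's: time / min | Thursday's: E / % |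
|---|---|---|---|---|---|
| 3.00 | 24 | 10.0 | 41 | 5.00 | 30 |
| 8.00 | 23 | 20.0 | 32 | 15.0 | 18 |
| 15.0 | 20 | 30.0 | 25 | 25.0 | 15 |
| 40.0 | 10 | 40.0 | 23 | 40.0 | 13 |

(standard deviation of a reading: 1.5 percentage points)

- what was read earlier has a scatter of 1.5 percentage points, one standard deviation

- which of these holds the largest part of the J at the end of winter (G / E / J)
- which of these holds the largest part of the J at the end of dusk (G / E / J)
- final E in dusk, as a percentage of the J charged

Dusk is the other end, and its neighbour is Thursday's run, charged 1.3 M of X against dusk's 1.25 M. We set that gap in X aside and treat the two as one flask: Thursday's last reading stands at 40.0 min, dusk ends at 80 min. Thursday's E drops from 30% to 15% by 25.0 min, then slows. The time gap between its last two readings over the logarithm of their ratio gives 105 min, and this tail time constant of E is what we carry. Those readings stand 2 percentage points apart with a scatter of 1.5 points each, so it is a rough reading. Over the further 40.0 min it takes Thursday's last 13% to 8.88%, our number for E in dusk. Since X exceeds J and our E comes out that low, we name G for dusk.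

The forecast named J for winter and G for dusk and set E in dusk at 11%, “possibly still drifting slowly down”, higher than our 8.88%.

Dusk ends with E at 8.67%, G at 28.8% and J at 0%; winter ends with J at 50.0%.

    J + X → E + D (k = 0.0270 M⁻¹ s⁻¹)
    X + E ⇌ G + D (K = 2.40, k = 0.0180 M⁻¹ s⁻¹)
    E + D → Q (k = 9.50 × 10⁻⁴ M⁻¹ s⁻¹)
    E ⇌ L (K = 2.10, k = 8.70 × 10⁻⁴ s⁻¹)

Dusk also holds Q at 40.3% of the J charged, more than G, but Q is not among the forms asked, and of those G stays above E. Started from dusk's own E of 12.3% at 40.0 min, the tail time constant gives 8.40% at 80 min.

A neighbour of dusk charged 0.50 M of X has Sunday's run, at 0.58 M, beside it: the tail time constant, read on Thursday's run and borrowed here, takes Sunday's last 23% over the same 40.0 min to 15.7% of E, and the computed neighbour ends at 16.0%.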